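# Proposal: synthesis of 2-[(2R)-2-acetoxytridecyl]-4-hydroxy-6-methoxybenzoic acid (14) by nickel-catalysed three-component assembly of the acetoxy stereocentre

Numbering used throughout: ring C1 carries the carboxyl group, C2 the side chain, C4 the phenol, C6 the methyl ether; the chain is C1′ (benzylic) to C13′, with the acetate on C2′.

## The problem

The target 14 is one benzene ring with four substituents and no ring fusion. The chain is unbranched, attached through C1′, and acetoxylated at C2′. The only stereocentre is C2′ (R); nothing else in the molecule can relay to it, so its configuration must come from a reagent or catalyst. C2′ lies between two methylene groups of nearly equal size (C1′ and C3′), so methods that read steric difference, such as reduction of the corresponding ketone, have little to distinguish. The C2′ oxygen stands delta to the carboxyl carbon: a free alcohol or alkoxide there, next to an ester, closes to a six-membered lactone (a 3-undecyl dihydroisocoumarin). The acetate therefore has to be in place whenever the carboxyl group is electrophilic, and it in turn rules out hydrolytic unmasking of the acid and the C4 phenol at the end. The two phenolic oxygens must be differentiated early, and any arylacetaldehyde-level intermediate can enolise and close on the ester to an isocoumarin. The enabling feature is that C2′ bears one hydrogen, one acyloxy group and two carbon arms. This is the pattern of an aldehyde carbon (C2′ with C1′ attached) that has taken up an acyl bromide and an alkyl nucleophile, so the acetyl group becomes the handle the catalyst reads.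

## Retrosynthesis

**14 to 13.** The two O–CH2Ph bonds are cut: the benzyl ester on C1 and the benzyl ether on C4. Hydrogenolysis is neutral and non-nucleophilic, so the secondary acetate is untouched and both groups fall in one operation. A methyl ester would need hydrolysis, which would take the acetate first. The precursor is benzyl 2-[(2R)-2-acetoxytridecyl]-4-(benzyloxy)-6-methoxybenzoate 13. The forward step only requires that the homobenzylic C2′–O bond is not hydrogenolysed, which is expected since it is not benzylic.

**13 to 8, 11 and 10.** Two bonds at C2′ are cut: the C2′–C3′ bond to the undecyl tail and the O–acyl bond of the acetate. This leads to the achiral aldehyde 8, acetyl bromide 11 and undecylzinc bromide 10, joined through the racemic 1-bromoalkyl acetate 12.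
- Cutting C1′–C2′ instead (lateral benzylic anion plus dodecanal) would be racemic and would deliver an alkoxide straight onto the ester.
- Cutting at the ketone stage would ask a reductant to distinguish two methylene arms.
- The chosen cut installs the acetate before the carbon–carbon bond and lets a chiral nickel catalyst distinguish acyloxy from alkyl, not alkyl from alkyl.

The forward reaction must form 12 cold and without ionisation, and must leave the hindered aryl ester alone. Reagent 10 comes from 1-bromoundecane 9 by zinc insertion.

**8 to 7 to 6.** No skeletal bond is cut; the C2′ oxidation level is adjusted from acid 6 through thioester 7 to aldehyde 8. Reducing the acid to the alcohol and reoxidising would put a primary alcohol next to the ester. The thioester/silane reduction goes directly to the aldehyde under neutral conditions and is selective over the benzyl ester.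

**6 to 4.** The C1′–C2′ bond is cut, giving toluate 4 and carbon dioxide via the lateral benzyllithium 5. The ortho ester acidifies the C2 methyl group. Carbon dioxide is chosen over a formyl donor because the carboxylate product is inert to further deprotonation and cannot cyclise, whereas direct formylation would give the isocoumarin.

**4 to 3 to 1 and 2.** The O–methyl bond and the two O–benzyl bonds are cut back to orsellinic acid 1 and benzyl bromide 2. The C6 hydroxyl (numbered as the 2-hydroxyl in the benzoate names of 1 and 3) is hydrogen-bonded to the carbonyl and reacts last. Two equivalents of 2 therefore give the benzyl ester and the C4 benzyl ether 3, and the remaining phenol is then methylated to 4. The whole ring substitution pattern is bought, not built.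

## Roads not taken

**Alternative 1:** The ring itself is cut, at the C1–C2 bond, and rebuilt last in a polyketide-style aromatisation.
- Forward key step: heating the diketo-dioxinone A2 (assembled from the silyl-protected hydroxymyristic acid A3) releases an acylketene. The alcohol that becomes the benzyl ester traps it, and the resulting triketo ester closes by aldol condensation and dehydration to the resorcylate A1.
- Merits: the stereocentre comes from A3 by very reliable chemistry (asymmetric hydrogenation of a beta-keto ester, or the natural acid). The ring regiochemistry is unambiguous. In certainty of absolute configuration this road is better than the chosen one.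
- Weak points: A1 has both phenols free, and the target needs the methyl group on the hydrogen-bonded, less reactive one. This forces protection of C4–OH, methylation of C6–OH, and then a silyl-to-acetyl exchange. The exchange exposes the free C2′ alcohol to the ortho ester, the very lactonisation hazard described above. A2 is a sensitive poly-beta-carbonyl compound needing several C-acylations.
- Comparison: the sequence is roughly twice as long. The chosen plan offers a purchasable ring whose phenols differentiate themselves, and an acetate delivered in the bond-forming event.

**Alternative 2:** Two ring bonds are cut, C1–C6 and C2–C3, and the arene is made by Diels–Alder benzannulation.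
- Forward key step: the silyloxy ketene-acetal diene A6 adds to the chiral acetoxy ynoate A5, its nucleophilic CH2 terminus bonding to the beta carbon. The adduct aromatises by expelling one methoxy group and gives A4 after desilylation.
- Merits: A4 already has the C4 phenol free and C6 methylated with no phenol protecting group, and is one hydrogenolysis from the target. The stereocentre of A5 would come from an enantiopure terminal epoxide. In protecting-group economy and security of configuration this road is as good as or better than the chosen one.
- Weak points: beta-alkyl ynoates are sluggish dienophiles, so a hydrolytically fragile diene has to be heated for a long time. In A5 the methylene between the alkyne and the acetoxy carbon invites isomerisation to the allenoate and beta-elimination of the acetate under those conditions. A5 itself needs four to five steps.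
- Comparison: the chosen plan offers a key step run below 0 °C, a pre-built aromatic core, and no thermal stress on the acetate.

**Alternative 3:** The C2–C1′ bond and the C1–carboxyl bond are cut together, by aryne insertion.
- Forward key step: fluoride releases the aryne from silyl triflate A8, and dibenzyl malonate A9 inserts across it. Regiochemistry is set by the methoxy group, and the product is the homophthalate A7.
- Merits: one mild step builds the ortho relationship without strong base on a benzyl ester. In that respect it is better than lateral lithiation.
- Weak points: it only builds the core and leaves the stereocentre unsolved. A7 carries two benzyl esters, and the aliphatic one must be taken selectively to the aldehyde, where it would converge on 8 and need the chosen key step anyway. A8 needs a multistep preparation from a resorcinol derivative.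
- Comparison: this road replaces steps 1 to 5, not step 7. The chosen plan reaches the same oxidation pattern in three steps from 1, with the two carboxyl groups differentiated from the start as acid and benzyl ester.

Key step: step 7

Assumption: the sense of induction of the nickel/ligand pair is taken by analogy, so the ligand enantiomer that gives the R acetate is to be fixed on a model aldehyde before the real run; orsellinic acid is taken as purchasable.

## Route

Step 1
Reactants: 1 orsellinic acid (2,4-dihydroxy-6-methylbenzoic acid); 2 benzyl bromide
Product: 3 benzyl 4-(benzyloxy)-2-hydroxy-6-methylbenzoate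
Conditions: 2 (2.1 equiv), K2CO3 (2.2 equiv), DMF, 0 °C to rt
Reagents that add atoms: none
Why: Carboxylate O-alkylation then Williamson etherification of the unchelated 4-OH; the 2-OH is hydrogen-bonded to the ester carbonyl and should stay free with two equivalents of halide, and ambient temperature avoids decarboxylation.

Step 2
Reactants: 3
Product: 4 benzyl 4-(benzyloxy)-2-methoxy-6-methylbenzoate
Conditions: MeI (3 equiv), K2CO3, DMF, 45 °C
Reagents that add atoms: iodomethane, CI
Why: Williamson etherification of the remaining chelated phenol under slightly forcing conditions; the benzyl ester and ether are inert to carbonate.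

Step 3
Reactants: 4
Product: 6 [5-(benzyloxy)-2-(benzyloxycarbonyl)-3-methoxyphenyl]acetic acid, via lateral benzyllithium 5 (not isolated)
Conditions: LiN(i-Pr)2 (1.15 equiv), THF, −78 °C, 20 min; CO2 (g); 1 M HCl
Reagents that add atoms: carbon dioxide, O=C=O
Why: Lateral lithiation of an ortho-toluate (the ester carbonyl directs the amide base to the adjacent methyl group and stabilises the anion as a dienolate) followed by carboxylation; the carboxylate formed is not deprotonated further and cannot cyclise, and the doubly ortho-substituted ester resists self-condensation at −78 °C.

Step 4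
Reactants: 6
Product: 7 benzyl 4-(benzyloxy)-2-[2-(ethylsulfanyl)-2-oxoethyl]-6-methoxybenzoate
Conditions: EtSH (1.5 equiv), EDC·HCl, DMAP (10 mol%), CH2Cl2, 0 °C to rt
Reagents that add atoms: ethanethiol, CCS
Why: Steglich-type carbodiimide thioesterification of the unhindered arylacetic acid; the aryl benzyl ester is a spectator.

Step 5
Reactants: 7
Product: 8 benzyl 4-(benzyloxy)-2-methoxy-6-(2-oxoethyl)benzoate
Conditions: Et3SiH (3 equiv), 10% Pd/C (5 mol%), acetone, rt; filtered through Celite, concentrated cold, used at once
Reagents that add atoms: none
Why: Fukuyama reduction: palladium inserts into the C–S bond and the silane delivers hydride, stopping at the aldehyde with no alcohol formed; the sulfur-moderated catalyst in an aprotic solvent should leave the benzyl ester and ether intact.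

Step 6
Reactants: 9 1-bromoundecane
Product: 10 undecylzinc bromide (titrated solution in DMA)
Conditions: Zn dust (1.5 equiv), I2 (5 mol%), DMA, 80 °C
Reagents that add atoms: zinc, [Zn]
Why: Direct oxidative insertion of iodine-activated zinc into a primary alkyl bromide in a polar amide solvent, the standard preparation of alkylzinc halides for Negishi coupling.

Step 7
Reactants: 8; 11 acetyl bromide; 10 undecylzinc bromide
Product: 13 benzyl 2-[(2R)-2-acetoxytridecyl]-4-(benzyloxy)-6-methoxybenzoate, via racemic 1-bromoalkyl acetate 12 (not isolated)
Conditions: 11 (1.0 equiv), ZnBr2 (2 mol%), CH2Cl2, −20 °C; then NiBr2·glyme (10 mol%), chiral pybox-type ligand (12 mol%), 10 (1.3 equiv), THF/DMA, −10 °C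
Reagents that add atoms: none
Why: Acetyl bromide adds across the aldehyde carbonyl to give racemic 12, forming the acetate O–acyl bond. The divalent nickel precatalyst is brought into the cycle by the organozinc; monovalent nickel abstracts bromine from 12 to leave a planar alpha-acetoxyalkyl radical, so both enantiomers of 12 converge. Transmetalation from 10 gives an undecyl–nickel complex that captures the radical, and reductive elimination from the trivalent dialkylnickel species forms the C2′–C3′ bond. The closest known reaction type is the nickel-catalysed enantioconvergent Negishi alkyl–alkyl coupling of racemic alpha-haloalkyl esters, generated from aldehyde and acyl bromide, with alkylzinc halides; no ring is closed. The C2′ stereocentre is set by the chiral ligand alone (catalyst control), which distinguishes the coordinating acetoxy group from the CH2Ar arm; the ligand enantiomer is chosen on a model aldehyde. Chemoselectivity over the aryl benzyl ester is secured by its two ortho substituents and the low nucleophilicity of the organozinc. Using 11 as the limiting reagent and letting it be consumed before 10 is added prevents nickel-catalysed acylation of the organozinc. Low temperature and immediate use of 8 counter enolisation toward the isocoumarin and loss of HBr from 12.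

Step 8
Reactants: 13
Product: 14 2-[(2R)-2-acetoxytridecyl]-4-hydroxy-6-methoxybenzoic acid
Conditions: H2 (1 atm), 10% Pd/C, EtOAc, rt
Reagents that add atoms: none
Why: Catalytic hydrogenolysis cleaves the benzyl ester and the benzyl ether together under neutral conditions; the C2′–O bond is homobenzylic and should not be cleaved, and without base or nucleophile the acetate neither migrates nor hydrolyses, so the stereocentre is untouched.

## Compound list

1 | orsellinic acid (2,4-dihydroxy-6-methylbenzoic acid) | Cc1cc(O)cc(O)c1C(=O)O | starting material
2 | benzyl bromide | BrCc1ccccc1 | starting material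
3 | benzyl 4-(benzyloxy)-2-hydroxy-6-methylbenzoate | Cc1cc(OCc2ccccc2)cc(O)c1C(=O)OCc1ccccc1 | intermediate
4 | benzyl 4-(benzyloxy)-2-methoxy-6-methylbenzoate | Cc1cc(OCc2ccccc2)cc(OC)c1C(=O)OCc1ccccc1 | intermediate
5 | benzyl 4-(benzyloxy)-2-(lithiomethyl)-6-methoxybenzoate (lateral benzyllithium) | [Li]Cc1cc(OCc2ccccc2)cc(OC)c1C(=O)OCc1ccccc1 | intermediate (not isolated)
6 | [5-(benzyloxy)-2-(benzyloxycarbonyl)-3-methoxyphenyl]acetic acid | OC(=O)Cc1cc(OCc2ccccc2)cc(OC)c1C(=O)OCc1ccccc1 | intermediate
7 | benzyl 4-(benzyloxy)-2-[2-(ethylsulfanyl)-2-oxoethyl]-6-methoxybenzoate | CCSC(=O)Cc1cc(OCc2ccccc2)cc(OC)c1C(=O)OCc1ccccc1 | intermediate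
8 | benzyl 4-(benzyloxy)-2-methoxy-6-(2-oxoethyl)benzoate | COc1cc(OCc2ccccc2)cc(CC=O)c1C(=O)OCc1ccccc1 | intermediate
9 | 1-bromoundecane | CCCCCCCCCCCBr | starting material
10 | undecylzinc bromide | CCCCCCCCCCC[Zn]Br | intermediate
11 | acetyl bromide | CC(=O)Br | starting material
12 | benzyl 2-(2-acetoxy-2-bromoethyl)-4-(benzyloxy)-6-methoxybenzoate (racemic) | CC(=O)OC(Br)Cc1cc(OCc2ccccc2)cc(OC)c1C(=O)OCc1ccccc1 | intermediate (not isolated)
13 | benzyl 2-[(2R)-2-acetoxytridecyl]-4-(benzyloxy)-6-methoxybenzoate | CCCCCCCCCCC[C@H](Cc1cc(OCc2ccccc2)cc(OC)c1C(=O)OCc1ccccc1)OC(C)=O | intermediate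
14 | 2-[(2R)-2-acetoxytridecyl]-4-hydroxy-6-methoxybenzoic acid | CCCCCCCCCCC[C@H](Cc1cc(O)cc(OC)c1C(=O)O)OC(C)=O | target

## Step count and least certain steps

Total: 8 steps. Longest linear sequence: 7 steps (steps 1 to 5, 7 and 8, from orsellinic acid); step 6 is a one-step side branch.

**Step 7 (key step).** Three processes threaten it.
- Ionisation of the alpha-bromo acetate next to the ortho ester: the ester carbonyl could capture the cation and lose its benzyl group (lactonisation), or HBr could be lost to a conjugated enol acetate.
- Enolisation of the aldehyde toward an isocoumarin before acetyl bromide has added.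
- Weak enantiodiscrimination, because acetyl is the smallest acyl group the catalyst can be asked to read and the ortho,ortho-disubstituted aryl arm is bulky.

Fallback, from 8 to 14, by reagent-controlled allylation and chain extension:
- Brown allylation of 8 with (+)-Ipc2B(allyl), the reagent from (−)-α-pinene (Et2O, −78 °C, ethanolamine work-up), should give benzyl 4-(benzyloxy)-2-[(2R)-2-hydroxypent-4-en-1-yl]-6-methoxybenzoate F1. The boron alkoxide is not nucleophilic toward the ester.
- F1 is acetylated without delay (Ac2O, pyridine, DMAP, 0 °C) to benzyl 2-[(2R)-2-acetoxypent-4-en-1-yl]-4-(benzyloxy)-6-methoxybenzoate F2.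
- Cross-metathesis of F2 with excess 1-decene (second-generation Grubbs catalyst, (H2IMes)(PCy3)Cl2Ru=CHPh, CH2Cl2, 40 °C) gives benzyl 2-[(2R,4E)-2-acetoxytridec-4-en-1-yl]-4-(benzyloxy)-6-methoxybenzoate F3. The alkene geometry is of no consequence.
- Hydrogenation over Pd/C (H2, EtOAc) saturates the alkene and removes both benzyl groups, rejoining the route at target 14.

**Step 3.** The base may deprotonate the OCH2Ph group of the benzyl ester (followed by acyl migration), or the lateral anion may attack the ester of a second molecule before carbon dioxide arrives.

Fallback, from 4 to 7, through the free-acid dianion: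
- Saponification of 4 (KOH, aqueous DMSO, 80 °C) gives 4-(benzyloxy)-2-methoxy-6-methylbenzoic acid F4.
- Its dianion (LiN(i-Pr)2, 2.3 equiv, THF, −78 to 0 °C) is carboxylated with CO2 to 4-(benzyloxy)-2-(carboxymethyl)-6-methoxybenzoic acid F5.
- Dehydration (Ac2O, toluene, 80 °C) closes the homophthalic anhydride 6-(benzyloxy)-8-methoxy-1H-isochromene-1,3(4H)-dione F6.
- Ethanethiol (DMAP cat., CH2Cl2, 0 °C) opens F6 at the unhindered, non-conjugated carbonyl to 4-(benzyloxy)-2-[2-(ethylsulfanyl)-2-oxoethyl]-6-methoxybenzoic acid F7.
- Benzylation of the hindered carboxylate (BnBr, KHCO3, DMF) returns to thioester 7.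

**Step 5.** The silane/palladium couple may begin transfer hydrogenolysis of the benzyl groups, and the aldehyde may be lost by enolisation and cyclisation on the catalyst or on silica.

Fallback, from 6 to 8, without palladium: chemoselective reduction of the free acid of 6 with BH3·SMe2 (THF, 0 °C) gives benzyl 4-(benzyloxy)-2-(2-hydroxyethyl)-6-methoxybenzoate F8. This is oxidised directly, before it can lactonise, with Dess–Martin periodinane (NaHCO3, CH2Cl2, 0 °C) to aldehyde 8.

## Further compounds

F1 | step 7 | benzyl 4-(benzyloxy)-2-[(2R)-2-hydroxypent-4-en-1-yl]-6-methoxybenzoate | C=CC[C@H](Cc1cc(OCc2ccccc2)cc(OC)c1C(=O)OCc1ccccc1)O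
F2 | step 7 | benzyl 2-[(2R)-2-acetoxypent-4-en-1-yl]-4-(benzyloxy)-6-methoxybenzoate | C=CC[C@H](Cc1cc(OCc2ccccc2)cc(OC)c1C(=O)OCc1ccccc1)OC(C)=O
F3 | step 7 | benzyl 2-[(2R,4E)-2-acetoxytridec-4-en-1-yl]-4-(benzyloxy)-6-methoxybenzoate | CCCCCCCC/C=C/C[C@H](Cc1cc(OCc2ccccc2)cc(OC)c1C(=O)OCc1ccccc1)OC(C)=O
F4 | step 3 | 4-(benzyloxy)-2-methoxy-6-methylbenzoic acid | Cc1cc(OCc2ccccc2)cc(OC)c1C(=O)O
F5 | step 3 | 4-(benzyloxy)-2-(carboxymethyl)-6-methoxybenzoic acid | OC(=O)Cc1cc(OCc2ccccc2)cc(OC)c1C(=O)O
F6 | step 3 | 6-(benzyloxy)-8-methoxy-1H-isochromene-1,3(4H)-dione | COc1cc(OCc2ccccc2)cc2CC(=O)OC(=O)c12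
F7 | step 3 | 4-(benzyloxy)-2-[2-(ethylsulfanyl)-2-oxoethyl]-6-methoxybenzoic acid | CCSC(=O)Cc1cc(OCc2ccccc2)cc(OC)c1C(=O)O
F8 | step 5 | benzyl 4-(benzyloxy)-2-(2-hydroxyethyl)-6-methoxybenzoate | OCCc1cc(OCc2ccccc2)cc(OC)c1C(=O)OCc1ccccc1
A1 | alternative 1 | benzyl 2-[(2R)-2-(tert-butyldimethylsilyloxy)tridecyl]-4,6-dihydroxybenzoate | CCCCCCCCCCC[C@H](Cc1cc(O)cc(O)c1C(=O)OCc1ccccc1)O[Si](C)(C)C(C)(C)C
A2 | alternative 1 | 6-[(6R)-6-(tert-butyldimethylsilyloxy)-2,4-dioxoheptadecyl]-2,2-dimethyl-4H-1,3-dioxin-4-one | CCCCCCCCCCC[C@H](CC(=O)CC(=O)CC1=CC(=O)OC(C)(C)O1)O[Si](C)(C)C(C)(C)C
A3 | alternative 1 | (3R)-3-(tert-butyldimethylsilyloxy)tetradecanoic acid | CCCCCCCCCCC[C@H](CC(=O)O)O[Si](C)(C)C(C)(C)C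
A4 | alternative 2 | benzyl 2-[(2R)-2-acetoxytridecyl]-4-hydroxy-6-methoxybenzoate | CCCCCCCCCCC[C@H](Cc1cc(O)cc(OC)c1C(=O)OCc1ccccc1)OC(C)=O
A5 | alternative 2 | benzyl (5R)-5-acetoxyhexadec-2-ynoate | CCCCCCCCCCC[C@H](CC#CC(=O)OCc1ccccc1)OC(C)=O
A6 | alternative 2 | 1,1-dimethoxy-3-(trimethylsilyloxy)buta-1,3-diene | COC(OC)=CC(=C)O[Si](C)(C)C
A7 | alternative 3 | benzyl 4-(benzyloxy)-2-[2-(benzyloxy)-2-oxoethyl]-6-methoxybenzoate | COc1cc(OCc2ccccc2)cc(CC(=O)OCc2ccccc2)c1C(=O)OCc1ccccc1
A8 | alternative 3 | 5-(benzyloxy)-3-methoxy-2-(trimethylsilyl)phenyl trifluoromethanesulfonate | COc1cc(OCc2ccccc2)cc(OS(=O)(=O)C(F)(F)F)c1[Si](C)(C)C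
A9 | alternative 3 | dibenzyl malonate | O=C(CC(=O)OCc1ccccc1)OCc1ccccc1
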